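**Two charges.** The flask holds more substrate than the violet run, under the same gas, so I ask what carries over from one to the other.

| flask | substrate | gas phase | remark | time |
|---|---|---|---|---|
| violet | 1.5 M | 200 mM (held) | run made earlier |  |
| flask | 2.3 M | 200 mM (held) |  | 40 min |

violet run (percent of the substrate charged)

| time / min | target / % | crystals / % |
|---|---|---|
| 2.50 | 1.0 | 0.4 |
| 4.00 | 1.0 | 0.1 |
| 8.00 | 1.6 | 0 |
| 12.0 | 4.4 | 0.6 |
| 20.0 | 7.2 | 0.4 |
| 30.0 | 10.4 | 0 |

(standard deviation of a reading: 0.5 percentage points)

- amounts and yields of target count crystals too
- given per volume of solution although it is solid: crystals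
- at the start none of the gas phase is in solution

* the target and crystals together standing at 40 min, as a percentage of the substrate charged
* concentration of dissolved gas in solution at 40 min, in percent of saturation

**First estimate.** Violet crystal readings stay near the scatter, so I count target. The last violet target reading is 10.4% at 30.0 min. Counting target as what consumes substrate, I reckon 94.8% of the substrate left on average. Assuming first order in substrate, this one reading gives a pseudo-first-order constant of 0.00366 min⁻¹. Over 40 min, I then reckon the flask at 14.6%.

**Shrinking substrate.** But the flask's substrate shrinks as it reacts. I put that answer back, and the mean substrate left lowers it to 13.6%.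

**Gas supply.** But the flask also asks for gas faster, at 8.41 mM min⁻¹ against 5.49 mM min⁻¹ in the violet run. I have no reading of the transfer. The early violet readings scatter by 0.5 percentage points, so they give me no lag, and I assume a gas lag of 2.50 min, the time of the first reading. Demand times lag, over saturation, is the gas deficit 10.5%, reckoned for the full charge. The violet run's is 6.86%. Going round once more, I scale the deficit by the substrate left, which puts c(dissolved gas) at 90.9% of saturation. I also scale the rate by the gas available, which gives 13.0%. The order in substrate remains an assumption, since the violet run has one charge.

**The result.** The forecast gives 13% and 85%, holding that “Dissolved gas should be near, but somewhat below, saturation”; my yield comes to the same figure from the same violet readings, and my gas stands higher. The flask gives 10.3% and 94.7%.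

    gas phase ⇌ dissolved gas, rate k1*(csat - [dissolved gas]) (kL = 0.00658 s⁻¹)
    substrate + dissolved gas → target (k = 4.79 × 10⁻⁴ M⁻¹ s⁻¹)
    crystals ⇌ target, rate k3*(cs3 - [target]) while solid is left; crystals form when [target] > cs3 (solubility = 1.10 M, k = 0.0184 s⁻¹)
    substrate + target → side product (k = 4.96 × 10⁻⁶ M⁻¹ s⁻¹)
    2 substrate → homo dimer (k = 1.55 × 10⁻⁴ M⁻¹ s⁻¹)

**Not at rest.** At 40.0 min the flask still holds 32% of its substrate. The deficit times that share is 3.36%, and the flask stands further short of saturation than that, at 5.30%. The same flask left until 2.5 h has 8.0% substrate, where the deficit times that share is 0.840% and the flask stands further short, at 1.36%. At 400 min the flask's substrate is down to 1.28%, target and crystals have reached 24.8%, and homo dimer has gone from 57.6% to 73.2%. The deficit times that share is then 0.134%, and c(dissolved gas) stands at 0.200 M.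

The runs stem from a simulated flask on assumed constants, and the scatter is random.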